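The ring is numbered C1 (carries the side chain), C2, C3 (carbinol), C4, C5 (C–OMe), C6 (CH–OAc), and the plan cuts C1–C2 and C5–C6. One Diels–Alder reaction joins a 3-siloxy-1,1-dimethoxybutadiene (C2–C5) to the C6=C1 double bond of an (R)-6-tridecyl-5,6-dihydropyranone, whose carbonyl ties the side-chain oxygen to C6. The step exploits the masked β-dicarbonyl hidden in the C3–OH/C4=C5–OMe unit and the C6 acetate, which is the Baeyer–Villiger image of that lactone carbonyl after methyl addition. The lactone stereocenter directs the diene to one face; the C1=C2 alkene is released last by selenoxide elimination.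

Key step: step 6

Remark: 1,1-dimethoxyethene is taken as commercially available; C1′ and C2′ denote the side-chain CH2 and carbinol carbons, C7 the lactone carbonyl carbon.

Step 1
Reactants: 1 tetradecanal
Product: 2 (R)-heptadec-1-en-4-ol
Conditions: allyltributylstannane, (S)-BINOL (10 mol%), Ti(OiPr)4 (10 mol%), 4 Å molecular sieves, CH2Cl2, −20 °C
Reagents that add atoms: allyltributylstannane, C=CC[Sn](CCCC)(CCCC)CCCC
Why: Keck asymmetric allylation; the titanium–BINOLate Lewis acid exposes one aldehyde face, which for an unbranched aliphatic aldehyde and (S)-BINOL should give the (R)-homoallylic alcohol (C2′).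

Step 2
Reactants: 2 (R)-heptadec-1-en-4-ol
Product: 3 (R)-heptadec-1-en-4-yl prop-2-enoate
Conditions: acryloyl chloride, Et3N, DMAP (cat.), CH2Cl2, 0 °C
Reagents that add atoms: acryloyl chloride, C=CC(=O)Cl
Why: O-acylation of the secondary alcohol (esterification), which does not touch the stereocenter.

Step 3
Reactants: 3 (R)-heptadec-1-en-4-yl prop-2-enoate
Product: 4 (R)-6-tridecyl-5,6-dihydro-2H-pyran-2-one
Conditions: second-generation Grubbs catalyst (5 mol%), CH2Cl2 (high dilution), 40 °C
Reagents that add atoms: none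
Why: Ring-closing metathesis of the acrylate with the terminal alkene closes the six-membered unsaturated lactone and releases ethene.

Step 4
Reactants: 5 1,1-dimethoxyethene
Product: 6 4,4-dimethoxybut-3-en-2-one
Conditions: acetyl chloride, Et3N, Et2O, 0 → 23 °C
Reagents that add atoms: acetyl chloride, CC(=O)Cl
Why: C-acylation of an electron-rich ketene acetal by an acid chloride gives the acylketene acetal.

Step 5
Reactants: 6 4,4-dimethoxybut-3-en-2-one
Product: 7 tert-butyl[(4,4-dimethoxybuta-1,3-dien-2-yl)oxy]dimethylsilane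
Conditions: TBSOTf, Et3N, Et2O, 0 °C
Reagents that add atoms: tert-butyldimethylsilyl trifluoromethanesulfonate, CC(C)(C)[Si](C)(C)OS(=O)(=O)C(F)(F)F
Why: Soft enolization and O-silylation of the methyl ketone give the 2-siloxy diene, which has no stereochemical element.

Step 6
Reactants: 4 (R)-6-tridecyl-5,6-dihydro-2H-pyran-2-one, 7 tert-butyl[(4,4-dimethoxybuta-1,3-dien-2-yl)oxy]dimethylsilane
Product: 8 (3R,4aS,8aS)-6-[(tert-butyldimethylsilyl)oxy]-8,8-dimethoxy-3-tridecyl-3,4,4a,5,8,8a-hexahydro-1H-isochromen-1-one (cis-fused, H-4a and H-8a on the face of the tridecyl group)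
Conditions: 7 (2.5 equiv), toluene, 110 °C, sealed tube
Reagents that add atoms: none
Why: Normal-electron-demand Diels–Alder reaction (concerted but asynchronous, at the limit a Mukaiyama–Michael addition followed by ring closure): the nucleophilic CH2 terminus of 7 (C2) bonds to the β-carbon of the lactone (C1) and the ketene-acetal carbon (C5) to the α-carbon (C6). The closest known reaction type is the cycloaddition of 1-alkoxy-3-siloxybutadienes with α,β-unsaturated lactones. The carbocycle is closed by an intermolecular suprafacial [4+2] cycloaddition in which both ring bonds form in the same event, giving a cis-fused bicyclic lactone. The new stereocenters C1 and C6 are controlled by the (R)-carbinol carbon C2′ in the lactone ring: the diene should add to the face anti to the pseudo-equatorial tridecyl group, and the cis fusion follows from the endocyclic alkene. The step needs regioselectivity and facial selectivity; the first is secured by the matched polarization of the donor diene and the enoate, the second by the half-chair of the 6-substituted dihydropyranone, while endo/exo selectivity is irrelevant because C2 and C5 carry no stereocenter.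

Step 7
Reactants: 8 (3R,4aS,8aS)-6-[(tert-butyldimethylsilyl)oxy]-8,8-dimethoxy-3-tridecyl-3,4,4a,5,8,8a-hexahydro-1H-isochromen-1-one
Product: 9 1-[(1R,6S)-4-[(tert-butyldimethylsilyl)oxy]-6-[(2R)-2-hydroxypentadecyl]-2,2-dimethoxycyclohex-3-en-1-yl]ethan-1-one (open form, in equilibrium with its cyclic hemiketal)
Conditions: MeLi (1.1 equiv), THF, −78 °C; then aq NH4Cl
Reagents that add atoms: methyllithium, [Li]C
Why: Mono-addition of an organolithium to a lactone at low temperature (the lithium lactolate resists a second addition) gives the methyl ketone, while the silyl enol ether and the ketal mask the ring carbonyls and C6 stays untouched.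

Step 8
Reactants: 9 1-[(1R,6S)-4-[(tert-butyldimethylsilyl)oxy]-6-[(2R)-2-hydroxypentadecyl]-2,2-dimethoxycyclohex-3-en-1-yl]ethan-1-one
Product: 10 (2R)-1-[(1S,6R)-6-acetyl-3-[(tert-butyldimethylsilyl)oxy]-5,5-dimethoxycyclohex-3-en-1-yl]pentadecan-2-yl acetate
Conditions: Ac2O, pyridine, DMAP (cat.), CH2Cl2, 0 → 23 °C
Reagents that add atoms: acetic anhydride, CC(=O)OC(C)=O
Why: DMAP-catalysed acetylation traps the open-chain tautomer at the C2′ hydroxyl, whose configuration is unchanged.

Step 9
Reactants: 10 (2R)-1-[(1S,6R)-6-acetyl-3-[(tert-butyldimethylsilyl)oxy]-5,5-dimethoxycyclohex-3-en-1-yl]pentadecan-2-yl acetate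
Product: 11 (2R)-1-[(1S,6S)-6-acetyl-5-methoxy-3-oxocyclohex-4-en-1-yl]pentadecan-2-yl acetate
Conditions: HCl (0.05 M), THF/H2O (10:1), 0 °C, short contact
Reagents that add atoms: none
Why: Acid-catalysed unmasking of the siloxy allylic ketal: vinylogous ionization of one methoxy group and loss of the silyl group give the 3-methoxy enone (vinylogous ester) regiospecifically toward C4, and brief exposure to dilute acid at 0 °C should leave the enolizable C6 center intact.

Step 10
Reactants: 11 (2R)-1-[(1S,6S)-6-acetyl-5-methoxy-3-oxocyclohex-4-en-1-yl]pentadecan-2-yl acetate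
Product: 12 (2R)-1-[(1S,6S)-6-acetoxy-5-methoxy-3-oxocyclohex-4-en-1-yl]pentadecan-2-yl acetate
Conditions: mCPBA, NaHCO3, CH2Cl2, 23 °C
Reagents that add atoms: 3-chloroperbenzoic acid, OOC(=O)c1cccc(Cl)c1
Why: Baeyer–Villiger oxidation: the secondary ring carbon C6 migrates in preference to methyl and with retention of configuration, so the acetyl group becomes the C6 acetate, and the electron-poor methoxy enone should resist the peracid.

Step 11
Reactants: 12 (2R)-1-[(1S,6S)-6-acetoxy-5-methoxy-3-oxocyclohex-4-en-1-yl]pentadecan-2-yl acetate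
Product: 14 (2R)-1-[(1R,2S,6S)-6-acetoxy-5-methoxy-3-oxo-2-(phenylselanyl)cyclohex-4-en-1-yl]pentadecan-2-yl acetate, via silyl dienol ether 13 (not isolated)
Conditions: TMSOTf, Et3N, CH2Cl2, −78 → 0 °C; then PhSeCl, −78 °C
Reagents that add atoms: phenylselenyl chloride, Cl[Se]c1ccccc1
Why: Soft enolization of the vinylogous ester toward C2 (cross-conjugated silyl dienol ether) followed by electrophilic α-selenenylation; selenium should enter C2 anti to the adjacent C1 side chain, that is cis to H-1.

Step 12
Reactants: 14 (2R)-1-[(1R,2S,6S)-6-acetoxy-5-methoxy-3-oxo-2-(phenylselanyl)cyclohex-4-en-1-yl]pentadecan-2-yl acetate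
Product: 15 (2R)-1-[(1R,2S,3S,6S)-6-acetoxy-3-hydroxy-5-methoxy-2-(phenylselanyl)cyclohex-4-en-1-yl]pentadecan-2-yl acetate
Conditions: NaBH4, CeCl3·7H2O, MeOH/THF, −78 °C; quench with aq NaHCO3
Reagents that add atoms: none
Why: Luche 1,2-reduction: the small hydride should add axially to the half-chair that keeps the C1 side chain and the C2 selenide equatorial, from the face opposite the pseudo-axial C6 acetate, setting the equatorial C3 alcohol cis to the C6 acetate (3R in the target).

Step 13
Reactants: 15 (2R)-1-[(1R,2S,3S,6S)-6-acetoxy-3-hydroxy-5-methoxy-2-(phenylselanyl)cyclohex-4-en-1-yl]pentadecan-2-yl acetate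
Product: 17 (2R)-1-[(3R,6S)-6-acetoxy-3-hydroxy-5-methoxycyclohexa-1,4-dien-1-yl]pentadecan-2-yl acetate (CNP0123936.1), via selenoxide 16 (not isolated)
Conditions: NaIO4, NaHCO3, THF/H2O, 0 → 23 °C
Reagents that add atoms: none
Why: Selenide oxidation and syn-elimination of the selenoxide: H-1 is syn to selenium and elimination toward the carbinol carbon C3 is disfavoured, so the C1=C2 alkene should form under neutral conditions that the acid-labile methoxy dienol tolerates, erasing the relay stereocenters C1 and C2.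

Compound list
1 | tetradecanal | CCCCCCCCCCCCCC=O | starting material
2 | (R)-heptadec-1-en-4-ol | CCCCCCCCCCCCC[C@H](CC=C)O | intermediate
3 | (R)-heptadec-1-en-4-yl prop-2-enoate | CCCCCCCCCCCCC[C@H](CC=C)OC(=O)C=C | intermediate
4 | (R)-6-tridecyl-5,6-dihydro-2H-pyran-2-one | CCCCCCCCCCCCC[C@@H]1CC=CC(=O)O1 | intermediate
5 | 1,1-dimethoxyethene | COC(=C)OC | starting material
6 | 4,4-dimethoxybut-3-en-2-one | CC(=O)C=C(OC)OC | intermediate
7 | tert-butyl[(4,4-dimethoxybuta-1,3-dien-2-yl)oxy]dimethylsilane | C=C(O[Si](C)(C)C(C)(C)C)C=C(OC)OC | intermediate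
8 | (3R,4aS,8aS)-6-[(tert-butyldimethylsilyl)oxy]-8,8-dimethoxy-3-tridecyl-3,4,4a,5,8,8a-hexahydro-1H-isochromen-1-one | CCCCCCCCCCCCC[C@@H]1C[C@H]2CC(O[Si](C)(C)C(C)(C)C)=CC(OC)(OC)[C@H]2C(=O)O1 | intermediate
9 | 1-[(1R,6S)-4-[(tert-butyldimethylsilyl)oxy]-6-[(2R)-2-hydroxypentadecyl]-2,2-dimethoxycyclohex-3-en-1-yl]ethan-1-one (open form of the cyclic hemiketal) | CCCCCCCCCCCCC[C@@H](O)C[C@H]1CC(O[Si](C)(C)C(C)(C)C)=CC(OC)(OC)[C@H]1C(C)=O | intermediate
10 | (2R)-1-[(1S,6R)-6-acetyl-3-[(tert-butyldimethylsilyl)oxy]-5,5-dimethoxycyclohex-3-en-1-yl]pentadecan-2-yl acetate | CCCCCCCCCCCCC[C@@H](OC(C)=O)C[C@H]1CC(O[Si](C)(C)C(C)(C)C)=CC(OC)(OC)[C@H]1C(C)=O | intermediate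
11 | (2R)-1-[(1S,6S)-6-acetyl-5-methoxy-3-oxocyclohex-4-en-1-yl]pentadecan-2-yl acetate | CCCCCCCCCCCCC[C@@H](OC(C)=O)C[C@H]1CC(=O)C=C(OC)[C@H]1C(C)=O | intermediate
12 | (2R)-1-[(1S,6S)-6-acetoxy-5-methoxy-3-oxocyclohex-4-en-1-yl]pentadecan-2-yl acetate | CCCCCCCCCCCCC[C@@H](OC(C)=O)C[C@H]1CC(=O)C=C(OC)[C@H]1OC(C)=O | intermediate
13 | (2R)-1-[(1S,6S)-6-acetoxy-5-methoxy-3-[(trimethylsilyl)oxy]cyclohexa-2,4-dien-1-yl]pentadecan-2-yl acetate | CCCCCCCCCCCCC[C@@H](OC(C)=O)C[C@H]1C=C(O[Si](C)(C)C)C=C(OC)[C@H]1OC(C)=O | intermediate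
14 | (2R)-1-[(1R,2S,6S)-6-acetoxy-5-methoxy-3-oxo-2-(phenylselanyl)cyclohex-4-en-1-yl]pentadecan-2-yl acetate | CCCCCCCCCCCCC[C@@H](OC(C)=O)C[C@H]1[C@H]([Se]c2ccccc2)C(=O)C=C(OC)[C@H]1OC(C)=O | intermediate
15 | (2R)-1-[(1R,2S,3S,6S)-6-acetoxy-3-hydroxy-5-methoxy-2-(phenylselanyl)cyclohex-4-en-1-yl]pentadecan-2-yl acetate | CCCCCCCCCCCCC[C@@H](OC(C)=O)C[C@H]1[C@H]([Se]c2ccccc2)[C@@H](O)C=C(OC)[C@H]1OC(C)=O | intermediate
16 | Se-oxide of 15 (both configurations at selenium) | CCCCCCCCCCCCC[C@@H](OC(C)=O)C[C@H]1[C@H]([Se](=O)c2ccccc2)[C@@H](O)C=C(OC)[C@H]1OC(C)=O | intermediate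
17 | (2R)-1-[(3R,6S)-6-acetoxy-3-hydroxy-5-methoxycyclohexa-1,4-dien-1-yl]pentadecan-2-yl acetate | CCCCCCCCCCCCC[C@H](CC1=C[C@@H](O)C=C(OC)[C@H]1OC(C)=O)OC(C)=O | target

Total step count: 13. Longest linear sequence: 11 (steps 1–3 and 6–13).

Steps most likely to fail

Step 6. The unsaturated δ-lactone is only a modest dienophile, so the cycloaddition may be slower than thermal decomposition or desilylation of the diene, and facial discrimination by the remote tridecyl group may be incomplete. The fallback replaces the neutral lactone by a cationic dienophile. It sets out from 4: methyllithium addition (THF, −78 °C) should give the lactol (6R)-2-methyl-6-tridecyl-5,6-dihydro-2H-pyran-2-ol F1, and methanol with pyridinium p-toluenesulfonate should turn it into the cyclic ketal (6R)-2-methoxy-2-methyl-6-tridecyl-5,6-dihydro-2H-pyran F2. Catalytic TMSOTf (CH2Cl2, −78 °C) should ionize F2 to a cyclic alkoxyallyl cation, which should undergo a cationic Diels–Alder reaction with 7 on the face anti to the tridecyl group. Dilute-acid work-up should then give 1-[(1S,6S)-6-[(2R)-2-hydroxypentadecyl]-2-methoxy-4-oxocyclohex-2-en-1-yl]ethan-1-one F3. Acetylation (Ac2O, pyridine, DMAP) comes back to the route at 11.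

Step 10. The peracid may epoxidize the methoxy-enone double bond, migration of C6 may be slow, and the C6 center (α to the acetyl group, γ to the vinylogous ester) may epimerize before it is oxidized. The fallback avoids both the enolizable ketone and the peracid by bringing C6 in as a carbon–boron bond. It sets out from 2: transesterification with dibutyl vinylboronate and ring-closing metathesis (second-generation Grubbs catalyst) should give the cyclic alkenylboronic half-ester (6R)-6-tridecyl-5,6-dihydro-2H-1,2-oxaborinin-2-ol F4. Cycloaddition with 7 should give the cis-fused boron analogue of 8, (3R)-6-[(tert-butyldimethylsilyl)oxy]-8,8-dimethoxy-3-tridecyl-3,4,4a,5,8,8a-hexahydro-1H-benzo[c][1,2]oxaborinin-1-ol F5. Oxidation of the C–B bond with NaBO3 (retention) and dilute-acid unmasking should give the diol (4S,5S)-4-hydroxy-5-[(2R)-2-hydroxypentadecyl]-3-methoxycyclohex-2-en-1-one F6. Acetylation of both hydroxyl groups comes back to the route at 12.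

Step 12. Hydride may be delivered anti to the selenium substituent from the other conformer, giving the C3 epimer, and the methoxy allylic alcohol may solvolyse under the Lewis-acidic conditions. The fallback replaces substrate control by reagent control. It sets out from 14: a Corey–Bakshi–Shibata reduction (2-methyl-CBS-oxazaborolidine of the hand that delivers the 3S alcohol, catecholborane, toluene, −78 °C), in which the catalyst selects the carbonyl face with the enone π-system as the large group, should lead directly to 15, where it comes back to the route. It makes no new compound (F0).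

Further compounds
F1 | step 6 | (6R)-2-methyl-6-tridecyl-5,6-dihydro-2H-pyran-2-ol | CCCCCCCCCCCCC[C@@H]1CC=CC(C)(O)O1
F2 | step 6 | (6R)-2-methoxy-2-methyl-6-tridecyl-5,6-dihydro-2H-pyran | CCCCCCCCCCCCC[C@@H]1CC=CC(C)(OC)O1
F3 | step 6 | 1-[(1S,6S)-6-[(2R)-2-hydroxypentadecyl]-2-methoxy-4-oxocyclohex-2-en-1-yl]ethan-1-one | CCCCCCCCCCCCC[C@@H](O)C[C@H]1CC(=O)C=C(OC)[C@H]1C(C)=O
F4 | step 10 | (6R)-6-tridecyl-5,6-dihydro-2H-1,2-oxaborinin-2-ol | CCCCCCCCCCCCC[C@@H]1CC=CB(O)O1
F5 | step 10 | (3R)-6-[(tert-butyldimethylsilyl)oxy]-8,8-dimethoxy-3-tridecyl-3,4,4a,5,8,8a-hexahydro-1H-benzo[c][1,2]oxaborinin-1-ol, cis-fused as in 8 | CCCCCCCCCCCCC[C@@H]1C[C@H]2CC(O[Si](C)(C)C(C)(C)C)=CC(OC)(OC)[C@H]2B(O)O1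
F6 | step 10 | (4S,5S)-4-hydroxy-5-[(2R)-2-hydroxypentadecyl]-3-methoxycyclohex-2-en-1-one | CCCCCCCCCCCCC[C@@H](O)C[C@H]1CC(=O)C=C(OC)[C@H]1O
F0 | step 12 | none | none
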